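**Retrosynthetic overview**

1. The target is (2S)-naringenin carrying a (2R)-1-methylpiperidin-2-yl group on C6 of ring A. C2' of the piperidine is a benzylic carbon ortho to the C5 phenol (and to O7), so it can serve as the exocyclic carbon of an ortho-quinone methide of ring A.
2. Last disconnections: N–CH3 (formaldehyde, through a transient N–CH2–O7 oxazine ring) and the benzyl groups on O7, O4' and N, all in one hydrogenation.
3. Key disconnection: the N–C2' bond of the piperidine, opened to an open-chain (E)-alkenyl carbamate on C6. Forward, a chiral acid turns this ortho-hydroxystyrene into the ortho-quinone methide and the carbamate closes the ring by an enantioselective 6-exo aza-Michael addition.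
4. The C6–alkenyl bond comes from a Suzuki–Miyaura coupling of a 6-iodide, placed by iodination ortho to the free 5-OH of 7,4'-di-O-benzylnaringenin.
5. Ring order: rings A, B and the pyranone ring C (with C2) arrive complete in (2S)-naringenin; the piperidine ring is closed last.

Key step: step 6

Assumption: commercial (2S)-naringenin of high enantiomeric purity is the source of C2 (a partly racemic lot would be upgraded by crystallisation or chiral chromatography); every later step is kept neutral or weakly acidic, because base opens the flavanone to the chalcone and would erase C2.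

**Route**

Step 1
Reactants: 1 (2S)-naringenin
Product: 2 (2S)-7-(benzyloxy)-2-[4-(benzyloxy)phenyl]-5-hydroxychroman-4-one
Conditions: BnOH (2.2 equiv), PPh3 (2.4 equiv), DIAD (2.4 equiv), THF, 0 °C to 23 °C
Reagents that add atoms: benzyl alcohol, OCc1ccccc1
Why: Mitsunobu etherification should alkylate the two acidic phenols (7-OH and 4'-OH) and leave the 5-OH, which is locked in a hydrogen bond to the C4 carbonyl, while the neutral conditions spare the base-labile C2 centre brought in with 1.

Step 2
Reactants: 2 (2S)-7-(benzyloxy)-2-[4-(benzyloxy)phenyl]-5-hydroxychroman-4-one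
Product: 3 (2S)-7-(benzyloxy)-2-[4-(benzyloxy)phenyl]-5-hydroxy-6-iodochroman-4-one
Conditions: BnMe3N·ICl2 (1.05 equiv), CaCO3, CH2Cl2–MeOH, 23 °C
Reagents that add atoms: benzyltrimethylammonium dichloroiodate, C[N+](C)(C)Cc1ccccc1.Cl[I-]Cl
Why: Electrophilic aromatic iodination of a phenol, in which the dichloroiodate should attack ring A ortho to its only free phenol (C6, next to the chelated 5-OH) rather than C8, as it does with 5-hydroxy-7-alkoxyflavones, while the benzyl-capped ring B and C2 are not touched.

Step 3
Reactants: 4 pent-4-yn-1-amine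
Product: 5 benzyl pent-4-yn-1-ylcarbamate
Conditions: CbzCl (1.05 equiv), NaHCO3, THF–H2O, 0 °C
Reagents that add atoms: benzyl chloroformate, O=C(Cl)OCc1ccccc1
Why: Schotten–Baumann N-acylation of a primary amine by a chloroformate, to which the terminal alkyne is inert.

Step 4
Reactants: 5 benzyl pent-4-yn-1-ylcarbamate
Product: 6 benzyl [(4E)-5-(4,4,5,5-tetramethyl-1,3,2-dioxaborolan-2-yl)pent-4-en-1-yl]carbamate
Conditions: HBpin (1.2 equiv), Cp2Zr(H)Cl (5 mol%), Et3N (10 mol%), neat, 60 °C
Reagents that add atoms: pinacolborane, CC1(C)OBOC1(C)C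
Why: Zirconium-catalysed hydroboration of a terminal alkyne, whose syn, anti-Markovnikov addition of the B–H bond should give the (E)-alkenylboronate with the carbamate N–H tolerated.

Step 5
Reactants: 3 (2S)-7-(benzyloxy)-2-[4-(benzyloxy)phenyl]-5-hydroxy-6-iodochroman-4-one and 6 benzyl [(4E)-5-(4,4,5,5-tetramethyl-1,3,2-dioxaborolan-2-yl)pent-4-en-1-yl]carbamate
Product: 7 benzyl {(4E)-5-[(2S)-7-(benzyloxy)-2-[4-(benzyloxy)phenyl]-5-hydroxy-4-oxochroman-6-yl]pent-4-en-1-yl}carbamate
Conditions: Pd(OAc)2 (5 mol%), SPhos (10 mol%), CsF (3 equiv), 1,4-dioxane, 50 °C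
Reagents that add atoms: none
Why: Suzuki–Miyaura coupling of an aryl iodide with an alkenylboronate, in which the biaryl phosphine should handle the doubly ortho-substituted iodide at low temperature with retention of alkene geometry, and fluoride as a weak activator avoids the base-induced opening of the flavanone that would erase C2.

Step 6
Reactants: 7 benzyl {(4E)-5-[(2S)-7-(benzyloxy)-2-[4-(benzyloxy)phenyl]-5-hydroxy-4-oxochroman-6-yl]pent-4-en-1-yl}carbamate
Product: 9 benzyl (2R)-2-[(2S)-7-(benzyloxy)-2-[4-(benzyloxy)phenyl]-5-hydroxy-4-oxochroman-6-yl]piperidine-1-carboxylate, via ortho-quinone methide 8 (not isolated)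
Conditions: TRIP, i.e. 3,3'-bis(2,4,6-triisopropylphenyl)-1,1'-binaphthyl-2,2'-diyl hydrogen phosphate (10 mol%, the enantiomer that delivers 9), PhMe, 4 Å MS, 30 °C
Reagents that add atoms: none
Why: Proposed new method: the chiral phosphoric acid relays the proton of the C5 phenol to the β-carbon of the styrene, which gives the ortho-quinone methide 8 bound to the phosphate, and the carbamate nitrogen adds to its exocyclic carbon while the phosphate holds both the methide oxygen (O5) and the N–H; the closest known reaction types are chiral phosphoric acid-catalysed enantioselective conjugate additions to ortho-quinone methides generated from ortho-hydroxystyrenes or ortho-hydroxybenzyl alcohols, and Brønsted acid-catalysed intramolecular hydroamination of styrenes by carbamates. The piperidine closes in the 6-exo-trig mode by an aza-Michael C–N bond formation that restores the aromaticity of ring A. The new stereocentre C2' is set by catalyst control, the 3,3'-aryl groups of the phosphate shielding one face of the planar methide, while the remote C2 has no influence; which enantiomer of the acid gives the R sense at C2' is to be established on the first run. The step needs attack of nitrogen at the benzylic carbon only, which the ortho-phenol polarisation and the five-atom tether secure, and a single quinone methide, which the benzyl ether on O7 secures by leaving O5 as the only free phenol. It also needs kinetic control: the product carbamate should ionise much more slowly than the styrene is protonated, because benzylic carbamates of this electron-rich type need a strong acid such as CF3CO2H to ionise.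

Step 7
Reactants: 9 benzyl (2R)-2-[(2S)-7-(benzyloxy)-2-[4-(benzyloxy)phenyl]-5-hydroxy-4-oxochroman-6-yl]piperidine-1-carboxylate
Product: 12 (2S)-5,7-dihydroxy-2-(4-hydroxyphenyl)-6-[(2R)-1-methylpiperidin-2-yl]chroman-4-one, via secondary amine 10 (not isolated), via fused 1,3-oxazine 11 (not isolated)
Conditions: H2 (1 atm), 10% Pd/C, EtOAc–MeOH, 23 °C; then 37% aq. CH2O (1.1 equiv), H2 (1 atm), 23 °C
Reagents that add atoms: formaldehyde, C=O
Why: Hydrogenolysis of the two benzyl ethers and the benzyl carbamate should free 10, whose secondary amine condenses with formaldehyde and the neighbouring phenol to the N,O-acetal 11 (a temporary ring), and hydrogenolysis of its C–O bond through the ring-opened iminium (reductive amination) leaves the N-methyl group without involving either stereocentre.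

**Compound list**

1 | (2S)-naringenin, (2S)-5,7-dihydroxy-2-(4-hydroxyphenyl)chroman-4-one | c1c(O)cc2c(c1O)C(=O)C[C@@H](c1ccc(O)cc1)O2 | starting material
2 | (2S)-7-(benzyloxy)-2-[4-(benzyloxy)phenyl]-5-hydroxychroman-4-one | c1c(OCc3ccccc3)cc2c(c1O)C(=O)C[C@@H](c1ccc(OCc4ccccc4)cc1)O2 | intermediate
3 | (2S)-7-(benzyloxy)-2-[4-(benzyloxy)phenyl]-5-hydroxy-6-iodochroman-4-one | Ic1c(OCc3ccccc3)cc2c(c1O)C(=O)C[C@@H](c1ccc(OCc4ccccc4)cc1)O2 | intermediate
4 | pent-4-yn-1-amine | C#CCCCN | starting material
5 | benzyl pent-4-yn-1-ylcarbamate | C#CCCCNC(=O)OCc1ccccc1 | intermediate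
6 | benzyl [(4E)-5-(4,4,5,5-tetramethyl-1,3,2-dioxaborolan-2-yl)pent-4-en-1-yl]carbamate | CC1(C)OB(/C=C/CCCNC(=O)OCc2ccccc2)OC1(C)C | intermediate
7 | benzyl {(4E)-5-[(2S)-7-(benzyloxy)-2-[4-(benzyloxy)phenyl]-5-hydroxy-4-oxochroman-6-yl]pent-4-en-1-yl}carbamate | O=C(NCCC/C=C/c1c(OCc3ccccc3)cc2c(c1O)C(=O)C[C@@H](c1ccc(OCc4ccccc4)cc1)O2)OCc1ccccc1 | intermediate
8 | ortho-quinone methide of 7: benzyl {5-[(2S)-7-(benzyloxy)-2-[4-(benzyloxy)phenyl]-4,5-dioxo-2,3-dihydrochromen-6-ylidene]pentyl}carbamate (not isolated) | O=C1C(=CCCCCNC(=O)OCc3ccccc3)C(OCc4ccccc4)=CC2=C1C(=O)C[C@@H](c5ccc(OCc6ccccc6)cc5)O2 | intermediate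
9 | benzyl (2R)-2-[(2S)-7-(benzyloxy)-2-[4-(benzyloxy)phenyl]-5-hydroxy-4-oxochroman-6-yl]piperidine-1-carboxylate | O=C(OCc1ccccc1)N1CCCC[C@@H]1c1c(OCc3ccccc3)cc2c(c1O)C(=O)C[C@@H](c1ccc(OCc4ccccc4)cc1)O2 | intermediate
10 | (2S)-5,7-dihydroxy-2-(4-hydroxyphenyl)-6-[(2R)-piperidin-2-yl]chroman-4-one (not isolated) | N1CCCC[C@@H]1c1c(O)cc2c(c1O)C(=O)C[C@@H](c1ccc(O)cc1)O2 | intermediate
11 | N,O-acetal of 10 with formaldehyde: the piperidine nitrogen and O7 bridged by CH2 in a 1,3-oxazine fused to ring A and to the piperidine, (S) at the chromanone C2 and (R) at the former C2' (not isolated) | C1N2CCCC[C@@H]2c3c(O1)cc4c(c3O)C(=O)C[C@@H](c5ccc(O)cc5)O4 | intermediate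
12 | (2S)-5,7-dihydroxy-2-(4-hydroxyphenyl)-6-[(2R)-1-methylpiperidin-2-yl]chroman-4-one | CN1CCCC[C@@H]1c1c(O)cc2c(c1O)C(=O)C[C@@H](c1ccc(O)cc1)O2 | target

**Step count and risks**

Total step count: 7 steps. Longest linear sequence: 5 steps (steps 1, 2, 5, 6 and 7, from 1 to 12); steps 3 and 4 make the side-chain fragment 6.

The three steps most likely to fail:

1. Step 6 (Proposed new method). What may go wrong: protonation of the styrene, whose ring oxygens are all conjugated to the C4 carbonyl, may be too slow with a phosphoric acid; facial selectivity in the C–N closure may be poor; or the product may re-ionise and lose its C2' configuration. Fallback, setting out from 7 and coming back at 9: the ring is closed without facial control by a known Brønsted acid-catalysed intramolecular hydroamination of the styrene by the carbamate (CF3SO3H, 5 mol%, PhMe, 23 °C). This should give 9 together with its C2' epimer, benzyl (2S)-2-[(2S)-7-(benzyloxy)-2-[4-(benzyloxy)phenyl]-5-hydroxy-4-oxochroman-6-yl]piperidine-1-carboxylate F1. Because C2 is fixed, the two are diastereomers and can be separated by chromatography or crystallisation. F1 is returned to the acid, which re-opens it through 8 and re-equilibrates the pair, so the material is funnelled to 9.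

2. Step 2. What may go wrong: attack of the iodinating agent at C8 (para to the 5-OH) or twofold iodination may compete with the wanted ortho attack at C6. Fallback, setting out from 2 and coming back at 7: the carbon substituent is delivered to C6 from O5 by a sigmatropic shift that can reach no other position.
 - Neutral Tsuji–Trost O-allylation of 2 (allyl methyl carbonate, Pd(PPh3)4, THF, 40 °C) should give (2S)-5-(allyloxy)-7-(benzyloxy)-2-[4-(benzyloxy)phenyl]chroman-4-one F2.
 - Claisen rearrangement (Eu(fod)3, 10 mol%, CHCl3, 60 °C) moves the allyl group to C6, the only open position ortho to O5, giving (2S)-6-allyl-7-(benzyloxy)-2-[4-(benzyloxy)phenyl]-5-hydroxychroman-4-one F3.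
 - Alkene isomerisation (RuHCl(CO)(PPh3)3, 5 mol%, PhMe, 80 °C) brings the double bond into conjugation, giving (2S)-7-(benzyloxy)-2-[4-(benzyloxy)phenyl]-5-hydroxy-6-[(E)-prop-1-enyl]chroman-4-one F4.
 - Cross-metathesis (second-generation Hoveyda–Grubbs catalyst, CH2Cl2, 40 °C) with benzyl pent-4-en-1-ylcarbamate F5, made from pent-4-en-1-amine and benzyl chloroformate as in step 3, should give 7.

3. Step 7. What may go wrong: over-reduction on palladium (the C4 carbonyl, or hydrogenolysis of the benzylic C2'–N bond), or aminomethylation at C8 by the formaldehyde-derived iminium once ring A is fully deprotected. Fallback, setting out from 9 and coming back at 12: the nitrogen is methylated while ring A is still benzylated, and no formaldehyde meets the free phloroglucinol ring.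
 - Hydrogenolysis in the presence of a nitrogen base (H2, 10% Pd/C, pyridine 0.5 equiv, MeOH), which is known to suppress cleavage of phenolic benzyl ethers, should remove only the carbamate and give (2S)-7-(benzyloxy)-2-[4-(benzyloxy)phenyl]-5-hydroxy-6-[(2R)-piperidin-2-yl]chroman-4-one F6.
 - Reductive amination with a hydride that does not touch the ketone (37% aq. CH2O, NaBH(OAc)3, AcOH, ClCH2CH2Cl, 0 °C) should give (2S)-7-(benzyloxy)-2-[4-(benzyloxy)phenyl]-5-hydroxy-6-[(2R)-1-methylpiperidin-2-yl]chroman-4-one F7.
 - A plain debenzylation (H2, 10% Pd/C, EtOAc–MeOH, 23 °C) then gives 12.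

Further compounds
F1 | step 6 | benzyl (2S)-2-[(2S)-7-(benzyloxy)-2-[4-(benzyloxy)phenyl]-5-hydroxy-4-oxochroman-6-yl]piperidine-1-carboxylate | O=C(OCc1ccccc1)N1CCCC[C@H]1c1c(OCc3ccccc3)cc2c(c1O)C(=O)C[C@@H](c1ccc(OCc4ccccc4)cc1)O2
F2 | step 2 | (2S)-5-(allyloxy)-7-(benzyloxy)-2-[4-(benzyloxy)phenyl]chroman-4-one | c1c(OCc3ccccc3)cc2c(c1OCC=C)C(=O)C[C@@H](c1ccc(OCc4ccccc4)cc1)O2
F3 | step 2 | (2S)-6-allyl-7-(benzyloxy)-2-[4-(benzyloxy)phenyl]-5-hydroxychroman-4-one | C=CCc1c(OCc3ccccc3)cc2c(c1O)C(=O)C[C@@H](c1ccc(OCc4ccccc4)cc1)O2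
F4 | step 2 | (2S)-7-(benzyloxy)-2-[4-(benzyloxy)phenyl]-5-hydroxy-6-[(E)-prop-1-enyl]chroman-4-one | C/C=C/c1c(OCc3ccccc3)cc2c(c1O)C(=O)C[C@@H](c1ccc(OCc4ccccc4)cc1)O2
F5 | step 2 | benzyl pent-4-en-1-ylcarbamate | C=CCCCNC(=O)OCc1ccccc1
F6 | step 7 | (2S)-7-(benzyloxy)-2-[4-(benzyloxy)phenyl]-5-hydroxy-6-[(2R)-piperidin-2-yl]chroman-4-one | N1CCCC[C@@H]1c1c(OCc3ccccc3)cc2c(c1O)C(=O)C[C@@H](c1ccc(OCc4ccccc4)cc1)O2
F7 | step 7 | (2S)-7-(benzyloxy)-2-[4-(benzyloxy)phenyl]-5-hydroxy-6-[(2R)-1-methylpiperidin-2-yl]chroman-4-one | CN1CCCC[C@@H]1c1c(OCc3ccccc3)cc2c(c1O)C(=O)C[C@@H](c1ccc(OCc4ccccc4)cc1)O2
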